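**Assumption:** the SMILES is read as methyl 2-[(3R,5S)-3,5-dimethyl-5-[(7E,9E,12Z)-pentadeca-7,9,12-trien-1-yl]-1,2-dioxolan-3-yl]acetate, in which the two ring methyl groups are trans. Penta-1,4-diyne is not a regular catalogue item, so its preparation is counted as step 1.

## Analysis of the target

Target 26 is a C20 chain (C1 = ester carbon, C20 = terminal methyl) with methyl branches at C3 and C5. C3 and C5 are bridged by an O–O unit, so C3, C4, C5 and the two oxygens form a 1,2-dioxolane. C3 (CH3, CH2CO2Me, C4, O) and C5 (CH3, the C6 chain, C4, O) are the only stereocentres: two fully substituted peroxy carbons in a 1,3-relationship, (3R,5S), methyl groups trans. At each of them the two carbon substituents differ only as CH3 against CH2R, so induction from one centre to the other is weak. The common ways of making a tertiary C–OO bond (O2 capture by a radical, hydroperoxide capture by a cation, reversible oxa-Michael addition) pass through planar or equilibrating intermediates.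

The feature used here is a hidden twofold axis. If C3 and C5 carry the same one-carbon arm, the trans-dimethyl dioxolane is C2-symmetric (axis through C4 and the midpoint of O–O). Both stereocentres are then C–O carbons bound to the two oxygens of one peroxide, so they can be set as a pair by two invertive alkylations of a single H2O2.

Sensitive groups:
- the O–O bond (reductants, low-valent metals, organolithium and Grignard reagents, catalytic hydrogenation);
- the β-peroxy ester (C2–H acidity, E1cB opening of the ring);
- the 12E,14E,17Z triene with its doubly allylic C16.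

The chain therefore has to be built after the peroxide by olefination, with diimide as the only reductant.

## Retrosynthetic reasoning

The C14=C15 bond of 26 is cut first, giving enal 20 and sulfone 24 (Julia–Kocienski). The enal/alkyl sulfone pairing is the E-selective one, the carbanion sits on the fragment that carries no peroxide, and the 17Z alkene comes ready-made from alcohol 21 (with thiol 22).

Enal 20 is cut at C12=C13 to aldehyde 18 and the two-carbon ylide 19. In 18 the methyl ester (C1) and the C12 aldehyde are both traced to one oxidation of enol ether alcohol 17. The C1–C2 bond of 17 comes from a one-carbon Wittig homologation of the ring-bound aldehyde 14 with salt 15. Until that oxidation, every carbonyl next to the ring is non-enolisable, so no base-sensitive β-peroxy carbonyl is carried through the basic steps.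

The C6–C7 bond of 14 is cut via alkene 13 to dialdehyde 10 and salt 11 (Wittig, then diimide). Dialdehyde 10 is C2-symmetric, so its two formyl groups are homotopic and mono-olefination gives one compound whichever group reacts. Breaking the symmetry costs no stereochemistry.

Dialdehyde 10 comes from tetraol 9 by glycol cleavage. In 9 the two C–O bonds of the dioxolane (C3–O and C5–O) are cut together, leading to bis-epoxide 7 and the peroxide reagent of step 4. This is the key disconnection. Each cut bond ends at a stereocentre, and each can be formed with inversion at an epoxide carbon whose configuration is set beforehand by reagent control. The forward reaction closes the ring and sets both quaternary stereocentres in one operation from an acyclic precursor. It has to attack the tertiary carbons with inversion, use the hydroperoxide (not a hydroxyl) for the second opening, and stop at one peroxide unit per molecule.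

Bis-epoxide 7 is traced to dienediol 6 by a twofold asymmetric epoxidation. Dienediol 6 comes from diyne 3 by a twofold methyl-metalation and trapping with a one-carbon electrophile, and 3 from 1 and 2. The heptane numbering of 6, 7 and 9 coincides with the target numbering for C2–C6.

## Alternatives that were turned down

Alternative 1: the textbook route. Disconnection: C5–O by radical hydroperoxysilylation and C3–O by intramolecular oxa-Michael addition. Forward key step: cobalt-catalysed Isayama–Mukaiyama hydroperoxysilylation of a 2-methyl-1-alkene gives silyl peroxide A1; desilylation and base then close the ring onto the enoate. Turned down because C5 is formed from a planar tertiary radical (racemic) and the oxa-Michael closure is reversible and sees only CH3 against CH2R at C5. All four stereoisomers would form, and the wanted one would need resolution and diastereomer separation. The cobalt hydride would also attack the diene, so the side chain would still have to be attached after the peroxide.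

Alternative 2: disconnection of the C2–C3 bond on a peroxycarbenium ion, with C5–O set earlier by invertive perhydrolysis of an enantioenriched oxetane. Forward key step: Lewis-acid ionisation of 3-methoxy-1,2-dioxolane A2 and addition of a silyl ketene acetal. Turned down because the nucleophile must choose a face of a planar cation whose only bias is CH3 against CH2R at the 1,3-related C5. About half of a late intermediate would be the wrong C3 epimer, and the sequence is linear. The doubly oxetane-based analogue of the chosen key step, bis-oxetane A3, would deliver two-carbon arms directly but was also set aside. Its precursor cannot be closed selectively, because each tertiary alkoxide would form a six-membered ether onto the other arm faster than a four-membered ring onto its own.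

Alternative 3: disconnection of C3–C4 and C5–O by a [3+2] annulation. Forward key step: ionisation of silyl peroxyketal A4 to a silylperoxycarbenium ion, addition to the 1,1-disubstituted alkene A5, and capture of the tertiary cation by the silylperoxy oxygen. It is convergent but was turned down: both new centres arise from planar cations without facial control or absolute control. The ester-substituted peroxycarbenium ion is destabilised and prone to elimination. The strongly Lewis-acidic conditions would again force a late attachment of the triene.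

Key step: step 4

## Route

Step 1
Reactants: 1 ethynylmagnesium bromide; 2 3-bromoprop-1-yne (propargyl bromide)
Product: 3 penta-1,4-diyne
Conditions: CuBr (cat.), THF, 0 °C → rt; THF washed out with aqueous NH4Cl, product distilled and used promptly
Reagents that add atoms: none
Why: Copper-catalysed coupling of an alkynyl Grignard reagent with a propargylic halide gives the skipped diyne by direct substitution; the product is volatile and base-sensitive and is carried on at once.

Step 2
Reactants: 3 penta-1,4-diyne
Product: 6 (2E,5E)-3,5-dimethylhepta-2,5-diene-1,7-diol, via bis(alkenyl)alane 4 (not isolated), via lithium alanate 5 (not isolated)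
Conditions: AlMe3, Cp2ZrCl2 (cat.), CH2Cl2, 0 °C → rt; then n-BuLi, THF, −78 °C; (CH2O)n, −78 °C → rt
Reagents that add atoms: trimethylaluminium, C[Al](C)C; paraformaldehyde (as formaldehyde), C=O
Why: Twofold Negishi zirconium-catalysed carboalumination; syn addition of methyl and aluminium with aluminium on the terminal carbon fixes both trisubstituted alkenes as E, and the alanate transfers the alkenyl group to formaldehyde with retention.

Step 3
Reactants: 6 (2E,5E)-3,5-dimethylhepta-2,5-diene-1,7-diol
Product: 7 (2S,3S,5S,6S)-2,3:5,6-diepoxy-3,5-dimethylheptane-1,7-diol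
Conditions: Ti(OiPr)4, L-(+)-diisopropyl tartrate, t-BuOOH (anhydrous), 4 Å MS, CH2Cl2, −20 °C
Reagents that add atoms: tert-butyl hydroperoxide, CC(C)(C)OO
Why: Twofold Sharpless asymmetric epoxidation of two geraniol-type E-allylic alcohols; the L-(+)-tartrate complex should deliver oxygen to the same face of each, giving the (2S,3S) arrangement twice. The rare wrong-face event ends in a separable meso diastereomer, so 7 should be essentially enantiopure.

Step 4
Reactants: 7 (2S,3S,5S,6S)-2,3:5,6-diepoxy-3,5-dimethylheptane-1,7-diol
Product: 9 (1S,1'S)-1,1'-[(3R,5R)-3,5-dimethyl-1,2-dioxolane-3,5-diyl]di(ethane-1,2-diol), via hydroperoxy epoxide 8 (not isolated)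
Conditions: H2O2 (anhydrous ethereal solution, 1.1 equiv, slow addition), H3PMo12O40 (5 mol%), Et2O/THF, 0 °C → rt, high dilution
Reagents that add atoms: hydrogen peroxide, OO
Why: Proposed new method: one molecule of H2O2 is alkylated twice by the two epoxides of 7, which has not been shown as one operation on a skipped bis-epoxide; the closest known reaction types are the molybdenum-catalysed perhydrolysis of trisubstituted epoxides with ethereal H2O2 (attack at the tertiary carbon, anti to the leaving oxygen) and the acid-promoted 5-exo cyclisation of hydroperoxy epoxides to 1,2-dioxolanes. The activated C2–C3 epoxide should be opened by H2O2 at the tertiary carbon C3 in a borderline SN2 process with inversion to give 8, whose hydroperoxide then attacks the tertiary carbon C5 of the second epoxide, again with inversion, and closes the dioxolane in a 5-exo-tet mode. The 5-exo closure at C5 should be preferred over 6-endo attack at C6 because C5 is the proximal and the more cation-stabilising carbon and C6 is deactivated by its CH2OH group. Both new stereocentres are controlled by the epoxide configurations set in step 3: two inversions turn (3S,5S) into (3R,5R), and no facial choice is involved, so the small difference between CH3 and CH2R plays no role. The step needs inversion and not ionisation at the tertiary carbons, which a mild hexavalent molybdenum catalyst, an ether solvent and low temperature should secure. It needs the hydroperoxide, and not the C2 hydroxyl (5-exo, tetrahydrofuran) or the C1 hydroxyl (6-exo), as the second nucleophile, which rests on the alpha effect and on the affinity of hexavalent molybdenum for peroxo ligands. It needs one H2O2 per molecule, which slow addition at high dilution should secure. Before the first opening the primary hydroxyls cannot reach the other epoxide, because the E geometry would force a trans-fused oxabicyclo[4.1.0]heptane.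

Step 5
Reactants: 9 (1S,1'S)-1,1'-[(3R,5R)-3,5-dimethyl-1,2-dioxolane-3,5-diyl]di(ethane-1,2-diol)
Product: 10 (3R,5R)-3,5-dimethyl-1,2-dioxolane-3,5-dicarbaldehyde
Conditions: NaIO4 on silica gel, CH2Cl2, rt
Reagents that add atoms: none
Why: Periodate glycol cleavage of both 1,2-diols; the dialkyl peroxide is inert to periodate, and the two aldehydes have no alpha hydrogen, so they can neither epimerise nor eliminate. Dialdehyde 10 is C2-symmetric.

Step 6
Reactants: 10 (3R,5R)-3,5-dimethyl-1,2-dioxolane-3,5-dicarbaldehyde; 11 (6-hydroxyhexyl)triphenylphosphonium bromide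
Product: 13 (3R,5R)-5-[(1Z)-7-hydroxyhept-1-en-1-yl]-3,5-dimethyl-1,2-dioxolane-3-carbaldehyde, via alkoxide ylide 12 (not isolated)
Conditions: 11, NaN(SiMe3)2 (2 equiv), THF, 0 °C; added to 10 (3 equiv), THF, −78 °C → 0 °C; unreacted 10 recovered
Reagents that add atoms: none
Why: Wittig olefination with a non-stabilised ylide; the two formyl groups of 10 are homotopic, so mono-olefination gives one compound, and keeping 10 in excess should hold double olefination low. The alkene geometry does not matter because the alkene is reduced next.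

Step 7
Reactants: 13 (3R,5R)-5-[(1Z)-7-hydroxyhept-1-en-1-yl]-3,5-dimethyl-1,2-dioxolane-3-carbaldehyde
Product: 14 (3R,5S)-5-(7-hydroxyheptyl)-3,5-dimethyl-1,2-dioxolane-3-carbaldehyde
Conditions: KO2CN=NCO2K (large excess, in portions), AcOH, pyridine, rt
Reagents that add atoms: none
Why: Diimide reduction: concerted syn transfer of H2 to the C6=C7 bond, which leaves O–O bonds and aldehydes untouched; the alkene adjoins a quaternary carbon, so a large excess of reagent is planned. The descriptor at C5 changes from R to S only through the CIP priorities.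

Step 8
Reactants: 14 (3R,5S)-5-(7-hydroxyheptyl)-3,5-dimethyl-1,2-dioxolane-3-carbaldehyde; 15 (methoxymethyl)triphenylphosphonium chloride
Product: 17 7-[(3S,5R)-5-(2-methoxyethenyl)-3,5-dimethyl-1,2-dioxolan-3-yl]heptan-1-ol (E/Z mixture), via methoxymethylene ylide 16 (not isolated)
Conditions: 15 (3 equiv), NaN(SiMe3)2, THF, 0 °C; then 14, −78 °C → 0 °C
Reagents that add atoms: none
Why: Wittig methoxymethylenation, a one-carbon homologation of the ring-bound aldehyde that brings in C1; the enol ether is inert to base, so no acidic C–H next to the peroxide carbon exists yet.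

Step 9
Reactants: 17 7-[(3S,5R)-5-(2-methoxyethenyl)-3,5-dimethyl-1,2-dioxolan-3-yl]heptan-1-ol
Product: 18 methyl 2-[(3R,5S)-3,5-dimethyl-5-(7-oxoheptyl)-1,2-dioxolan-3-yl]acetate
Conditions: pyridinium chlorochromate C5H5NH[CrO3Cl] (5 equiv), NaOAc, 4 Å MS, CH2Cl2, 0 °C → rt
Reagents that add atoms: pyridinium chlorochromate, [O-][Cr](=O)(=O)Cl.c1cc[nH+]cc1
Why: Known chlorochromate oxidation of enol ethers to esters (C-protonation at C2, capture of the oxocarbenium ion by chlorochromate, collapse to the methyl ester), run together with the standard oxidation of the primary alcohol to the aldehyde; both groups are unveiled without base.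

Step 10
Reactants: 18 methyl 2-[(3R,5S)-3,5-dimethyl-5-(7-oxoheptyl)-1,2-dioxolan-3-yl]acetate; 19 (triphenylphosphoranylidene)acetaldehyde
Product: 20 methyl 2-[(3R,5S)-3,5-dimethyl-5-[(7E)-9-oxonon-7-en-1-yl]-1,2-dioxolan-3-yl]acetate
Conditions: 19 (1.2 equiv), toluene, 60 °C
Reagents that add atoms: none
Why: Wittig reaction with a stabilised ylide should give the 12E enal; the ylide is too weakly basic to enolise the β-peroxy ester, and the temperature is well below that of O–O homolysis.

Step 11
Reactants: 21 (3Z)-hex-3-en-1-ol; 22 1-phenyl-1H-tetrazole-5-thiol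
Product: 23 5-[(3Z)-hex-3-en-1-ylsulfanyl]-1-phenyl-1H-tetrazole
Conditions: PPh3, diisopropyl azodicarboxylate, THF, 0 °C → rt
Reagents that add atoms: none
Why: Mitsunobu thioetherification of a primary alcohol; the Z alkene is a spectator.

Step 12
Reactants: 23 5-[(3Z)-hex-3-en-1-ylsulfanyl]-1-phenyl-1H-tetrazole
Product: 24 5-[(3Z)-hex-3-ene-1-sulfonyl]-1-phenyl-1H-tetrazole
Conditions: H2O2 (30% aq.), (NH4)6Mo7O24·4H2O (cat.), EtOH, 0 °C → rt
Reagents that add atoms: hydrogen peroxide, OO
Why: Molybdate-catalysed oxidation of sulfide to sulfone; this system oxidises sulfur much faster than an isolated disubstituted alkene.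

Step 13
Reactants: 20 methyl 2-[(3R,5S)-3,5-dimethyl-5-[(7E)-9-oxonon-7-en-1-yl]-1,2-dioxolan-3-yl]acetate; 24 5-[(3Z)-hex-3-ene-1-sulfonyl]-1-phenyl-1H-tetrazole
Product: 26 methyl 2-[(3R,5S)-3,5-dimethyl-5-[(7E,9E,12Z)-pentadeca-7,9,12-trien-1-yl]-1,2-dioxolan-3-yl]acetate, via sulfonyl carbanion 25 (not isolated)
Conditions: 24 (1.3 equiv), KN(SiMe3)2 (1.2 equiv), DME, −78 °C; then 20, −78 → −20 °C
Reagents that add atoms: none
Why: Julia–Kocienski olefination: addition of the metalated phenyltetrazolyl sulfone to the enal, Smiles rearrangement and loss of SO2 and the tetrazolone should give the 14E alkene, since the alkyl sulfone/enal pairing is the E-selective one. The amide base is consumed before 20 is added and the sulfonyl carbanion is a weaker base than an ester enolate, so the β-peroxy ester should not be opened.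

## Compound list

1 | ethynylmagnesium bromide | C#C[Mg]Br | starting material
2 | 3-bromoprop-1-yne | C#CCBr | starting material
3 | penta-1,4-diyne | C#CCC#C | intermediate
4 | [(1E,4E)-2,4-dimethylpenta-1,4-diene-1,5-diyl]bis(dimethylalane) | C[Al](C)/C=C(\C)C/C(C)=C/[Al](C)C | intermediate
5 | dilithium [(1E,4E)-2,4-dimethylpenta-1,4-diene-1,5-diyl]bis[butyl(dimethyl)aluminate] | [Li+].[Li+].CCCC[Al-](C)(C)/C=C(\C)C/C(C)=C/[Al-](C)(C)CCCC | intermediate
6 | (2E,5E)-3,5-dimethylhepta-2,5-diene-1,7-diol | OC/C=C(\C)C/C(C)=C/CO | intermediate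
7 | (2S,3S,5S,6S)-2,3:5,6-diepoxy-3,5-dimethylheptane-1,7-diol | OC[C@@H]1O[C@@]1(C)C[C@]2(C)O[C@H]2CO | intermediate
8 | (2S,3R)-3-hydroperoxy-4-[(2S,3S)-3-(hydroxymethyl)-2-methyloxiran-2-yl]-3-methylbutane-1,2-diol | OC[C@H](O)[C@@](OO)(C)C[C@]1(C)O[C@H]1CO | intermediate
9 | (1S,1'S)-1,1'-[(3R,5R)-3,5-dimethyl-1,2-dioxolane-3,5-diyl]di(ethane-1,2-diol) | OC[C@H](O)[C@@]1(C)C[C@@](C)(OO1)[C@@H](O)CO | intermediate
10 | (3R,5R)-3,5-dimethyl-1,2-dioxolane-3,5-dicarbaldehyde | O=C[C@@]1(C)C[C@@](C)(OO1)C=O | intermediate
11 | (6-hydroxyhexyl)triphenylphosphonium bromide | OCCCCCC[P+](c1ccccc1)(c1ccccc1)c1ccccc1.[Br-] | starting material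
12 | sodium 6-(triphenyl-λ5-phosphanylidene)hexan-1-olate | [Na+].[O-]CCCCCC=P(c1ccccc1)(c1ccccc1)c1ccccc1 | intermediate
13 | (3R,5R)-5-[(1Z)-7-hydroxyhept-1-en-1-yl]-3,5-dimethyl-1,2-dioxolane-3-carbaldehyde | O=C[C@@]1(C)C[C@@](C)(OO1)/C=C\CCCCCO | intermediate
14 | (3R,5S)-5-(7-hydroxyheptyl)-3,5-dimethyl-1,2-dioxolane-3-carbaldehyde | O=C[C@@]1(C)C[C@@](C)(OO1)CCCCCCCO | intermediate
15 | (methoxymethyl)triphenylphosphonium chloride | COC[P+](c1ccccc1)(c1ccccc1)c1ccccc1.[Cl-] | starting material
16 | (methoxymethylidene)triphenyl-λ5-phosphane | COC=P(c1ccccc1)(c1ccccc1)c1ccccc1 | intermediate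
17 | 7-[(3S,5R)-5-(2-methoxyethenyl)-3,5-dimethyl-1,2-dioxolan-3-yl]heptan-1-ol (E/Z mixture) | COC=C[C@@]1(C)C[C@@](C)(OO1)CCCCCCCO | intermediate
18 | methyl 2-[(3R,5S)-3,5-dimethyl-5-(7-oxoheptyl)-1,2-dioxolan-3-yl]acetate | COC(=O)C[C@@]1(C)C[C@@](C)(OO1)CCCCCCC=O | intermediate
19 | (triphenylphosphoranylidene)acetaldehyde | O=CC=P(c1ccccc1)(c1ccccc1)c1ccccc1 | starting material
20 | methyl 2-[(3R,5S)-3,5-dimethyl-5-[(7E)-9-oxonon-7-en-1-yl]-1,2-dioxolan-3-yl]acetate | COC(=O)C[C@@]1(C)C[C@@](C)(OO1)CCCCCC/C=C/C=O | intermediate
21 | (3Z)-hex-3-en-1-ol | CC/C=C\CCO | starting material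
22 | 1-phenyl-1H-tetrazole-5-thiol | SC1=NN=NN1c1ccccc1 | starting material
23 | 5-[(3Z)-hex-3-en-1-ylsulfanyl]-1-phenyl-1H-tetrazole | CC/C=C\CCSC1=NN=NN1c1ccccc1 | intermediate
24 | 5-[(3Z)-hex-3-ene-1-sulfonyl]-1-phenyl-1H-tetrazole | CC/C=C\CCS(=O)(=O)C1=NN=NN1c1ccccc1 | intermediate
25 | potassium (3Z)-1-[(1-phenyl-1H-tetrazol-5-yl)sulfonyl]hex-3-en-1-ide | [K+].CC/C=C\C[CH-]S(=O)(=O)C1=NN=NN1c1ccccc1 | intermediate
26 | methyl 2-[(3R,5S)-3,5-dimethyl-5-[(7E,9E,12Z)-pentadeca-7,9,12-trien-1-yl]-1,2-dioxolan-3-yl]acetate | CC/C=C\C/C=C/C=C/CCCCCC[C@@]1(C)C[C@](C)(CC(=O)OC)OO1 | target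

## Step count and least certain steps

Total step count: 13. Longest linear sequence: 11 (steps 1–10 and 13); steps 11 and 12 prepare sulfone 24.

**Step 4 (key step, proposed new method).** Most likely failure: the second ring closure is diverted to ether formation, because the C2 hydroxyl freed by the first opening can attack C5 in the same 5-exo sense as the hydroperoxide. Two further risks are partial ionisation at the tertiary carbons, which would erode the configuration, and opening of both epoxides by two molecules of H2O2.

Fallback (sets out from 6, returns at 9; known reaction types only). The two C–O bonds are made in separate operations and the interfering diol is capped in between.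
- 6 is epoxidised on one side only with the step 3 catalyst and a deficit of t-BuOOH (6 and 7 recycled), giving [(2S,3S)-3-[(2E)-4-hydroxy-2-methylbut-2-en-1-yl]-3-methyloxiran-2-yl]methanol F1.
- Perhydrolysis with excess ethereal H2O2 and catalytic TfOH gives (2S,3R,5E)-3-hydroperoxy-3,5-dimethylhept-5-ene-1,2,7-triol F2.
- 2-Methoxypropene and pyridinium p-toluenesulfonate cap the diol as an acetonide and the hydroperoxide as a peroxyketal; brief methanolysis releases the more labile mixed ketal on the allylic hydroxyl. This gives (2E,5R)-5-[(4S)-2,2-dimethyl-1,3-dioxolan-4-yl]-5-[(2-methoxypropan-2-yl)peroxy]-3-methylhex-2-en-1-ol F3.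
- A second Sharpless epoxidation with the same tartrate gives [(2S,3S)-3-{(2R)-2-[(4S)-2,2-dimethyl-1,3-dioxolan-4-yl]-2-[(2-methoxypropan-2-yl)peroxy]propyl}-3-methyloxiran-2-yl]methanol F4.
- Aqueous acetic acid frees the hydroperoxide, which closes onto C5 (5-exo, inversion) while the C2 oxygen is still held in the acetonide; continued hydrolysis removes the acetonide and gives 9.

**Step 2.** Most likely failure: incomplete second carbometalation, or metalation and isomerisation of the skipped diyne at its acidic C–H positions, which would give mixtures of mono-adducts and allenes.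

Fallback (from 3, back at 6). The methyl groups are introduced by hydroalumination, iodination and methylation instead of carbometalation.
- 3 is deprotonated twice with EtMgBr and trapped with paraformaldehyde to give hepta-2,5-diyne-1,7-diol F5.
- Hydroxyl-directed trans-hydroalumination with NaAlH2(OCH2CH2OMe)2 and iodination gives (2Z,5Z)-3,5-diiodohepta-2,5-diene-1,7-diol F6.
- Me2CuLi replaces both iodides by methyl with retention and gives 6.

**Step 6.** Most likely failure: olefination of both formyl groups, together with attack of the basic ylide and alkoxide on the excess dialdehyde, so that recovery of 10 is poor.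

Fallback (from 9, back at 13). The statistical event is moved to a protection step whose other components are recycled by simple hydrolysis.
- 9 is converted with 2,2-dimethoxypropane and pyridinium p-toluenesulfonate into the mono-acetonide (1S)-1-[(3R,5R)-5-[(4S)-2,2-dimethyl-1,3-dioxolan-4-yl]-3,5-dimethyl-1,2-dioxolan-3-yl]ethane-1,2-diol F7.
- NaIO4 cleaves the free diol to (3R,5R)-5-[(4S)-2,2-dimethyl-1,3-dioxolan-4-yl]-3,5-dimethyl-1,2-dioxolane-3-carbaldehyde F8.
- Excess ylide 12 gives (6Z)-7-[(3R,5R)-5-[(4S)-2,2-dimethyl-1,3-dioxolan-4-yl]-3,5-dimethyl-1,2-dioxolan-3-yl]hept-6-en-1-ol F9.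
- Aqueous acetic acid removes the acetonide to give (1S)-1-[(3R,5R)-5-[(1Z)-7-hydroxyhept-1-en-1-yl]-3,5-dimethyl-1,2-dioxolan-3-yl]ethane-1,2-diol F10.
- NaIO4 then gives 13.

**Step 9.** Most likely failure: acid-promoted ionisation of the C3–O bond, because the enol ether makes C3 a vinylogous peroxyketal carbon and the ring can open. Oxidative cleavage of the enol ether double bond is a second risk.

Fallback (from 17, back at 18). The two oxidations are separated and chromium is avoided.
- Oxalic acid on wet silica hydrolyses the enol ether to 2-[(3R,5S)-5-(7-hydroxyheptyl)-3,5-dimethyl-1,2-dioxolan-3-yl]acetaldehyde F11.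
- Pinnick oxidation (NaClO2, NaH2PO4, 2-methyl-2-butene) gives 2-[(3R,5S)-5-(7-hydroxyheptyl)-3,5-dimethyl-1,2-dioxolan-3-yl]acetic acid F12.
- Trimethylsilyldiazomethane gives methyl 2-[(3R,5S)-5-(7-hydroxyheptyl)-3,5-dimethyl-1,2-dioxolan-3-yl]acetate F13.
- Dess–Martin periodinane gives 18.

**Step 13.** Most likely failure: deprotonation at C2 of the β-peroxy ester by residual base, followed by E1cB opening of the dioxolane. Incomplete E selectivity at C14=C15 is a second risk.

Fallback (from 17, back at 26). The ester is kept masked as the base-stable enol ether through both olefinations.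
- Dess–Martin periodinane oxidises 17 to 7-[(3S,5R)-5-(2-methoxyethenyl)-3,5-dimethyl-1,2-dioxolan-3-yl]heptanal F14.
- Ylide 19 gives (2E)-9-[(3S,5R)-5-(2-methoxyethenyl)-3,5-dimethyl-1,2-dioxolan-3-yl]non-2-enal F15.
- Carbanion 25, made from 24 as in step 13, gives (3R,5S)-3-(2-methoxyethenyl)-3,5-dimethyl-5-[(7E,9E,12Z)-pentadeca-7,9,12-trien-1-yl]-1,2-dioxolane F16.
- Buffered pyridinium chlorochromate C5H5NH[CrO3Cl] oxidises the enol ether to the methyl ester and gives 26.

## Further compounds

F1 | step 4 | [(2S,3S)-3-[(2E)-4-hydroxy-2-methylbut-2-en-1-yl]-3-methyloxiran-2-yl]methanol | OC[C@@H]1O[C@@]1(C)C/C(C)=C/CO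
F2 | step 4 | (2S,3R,5E)-3-hydroperoxy-3,5-dimethylhept-5-ene-1,2,7-triol | OC[C@H](O)[C@@](OO)(C)C/C(C)=C/CO
F3 | step 4 | (2E,5R)-5-[(4S)-2,2-dimethyl-1,3-dioxolan-4-yl]-5-[(2-methoxypropan-2-yl)peroxy]-3-methylhex-2-en-1-ol | CC1(C)OC[C@H](O1)[C@@](OOC(C)(C)OC)(C)C/C(C)=C/CO
F4 | step 4 | [(2S,3S)-3-{(2R)-2-[(4S)-2,2-dimethyl-1,3-dioxolan-4-yl]-2-[(2-methoxypropan-2-yl)peroxy]propyl}-3-methyloxiran-2-yl]methanol | CC1(C)OC[C@H](O1)[C@@](OOC(C)(C)OC)(C)C[C@]2(C)O[C@H]2CO
F5 | step 2 | hepta-2,5-diyne-1,7-diol | OCC#CCC#CCO
F6 | step 2 | (2Z,5Z)-3,5-diiodohepta-2,5-diene-1,7-diol | OC/C=C(\I)C/C(I)=C/CO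
F7 | step 6 | (1S)-1-[(3R,5R)-5-[(4S)-2,2-dimethyl-1,3-dioxolan-4-yl]-3,5-dimethyl-1,2-dioxolan-3-yl]ethane-1,2-diol | CC1(C)OC[C@H](O1)[C@@]2(C)C[C@@](C)(OO2)[C@@H](O)CO
F8 | step 6 | (3R,5R)-5-[(4S)-2,2-dimethyl-1,3-dioxolan-4-yl]-3,5-dimethyl-1,2-dioxolane-3-carbaldehyde | CC1(C)OC[C@H](O1)[C@@]2(C)C[C@@](C)(OO2)C=O
F9 | step 6 | (6Z)-7-[(3R,5R)-5-[(4S)-2,2-dimethyl-1,3-dioxolan-4-yl]-3,5-dimethyl-1,2-dioxolan-3-yl]hept-6-en-1-ol | CC1(C)OC[C@H](O1)[C@@]2(C)C[C@@](C)(OO2)/C=C\CCCCCO
F10 | step 6 | (1S)-1-[(3R,5R)-5-[(1Z)-7-hydroxyhept-1-en-1-yl]-3,5-dimethyl-1,2-dioxolan-3-yl]ethane-1,2-diol | OC[C@H](O)[C@@]1(C)C[C@@](C)(OO1)/C=C\CCCCCO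
F11 | step 9 | 2-[(3R,5S)-5-(7-hydroxyheptyl)-3,5-dimethyl-1,2-dioxolan-3-yl]acetaldehyde | O=CC[C@@]1(C)C[C@@](C)(OO1)CCCCCCCO
F12 | step 9 | 2-[(3R,5S)-5-(7-hydroxyheptyl)-3,5-dimethyl-1,2-dioxolan-3-yl]acetic acid | OC(=O)C[C@@]1(C)C[C@@](C)(OO1)CCCCCCCO
F13 | step 9 | methyl 2-[(3R,5S)-5-(7-hydroxyheptyl)-3,5-dimethyl-1,2-dioxolan-3-yl]acetate | COC(=O)C[C@@]1(C)C[C@@](C)(OO1)CCCCCCCO
F14 | step 13 | 7-[(3S,5R)-5-(2-methoxyethenyl)-3,5-dimethyl-1,2-dioxolan-3-yl]heptanal | COC=C[C@@]1(C)C[C@@](C)(OO1)CCCCCCC=O
F15 | step 13 | (2E)-9-[(3S,5R)-5-(2-methoxyethenyl)-3,5-dimethyl-1,2-dioxolan-3-yl]non-2-enal | COC=C[C@@]1(C)C[C@@](C)(OO1)CCCCCC/C=C/C=O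
F16 | step 13 | (3R,5S)-3-(2-methoxyethenyl)-3,5-dimethyl-5-[(7E,9E,12Z)-pentadeca-7,9,12-trien-1-yl]-1,2-dioxolane | COC=C[C@@]1(C)C[C@@](C)(OO1)CCCCCC/C=C/C=C/C/C=C\CC
A1 | alternative 1 | methyl (2E)-12-[(tert-butyldimethylsilyl)oxy]-3,5-dimethyl-5-[(triethylsilyl)peroxy]dodec-2-enoate | COC(=O)/C=C(\C)CC(C)(OO[Si](CC)(CC)CC)CCCCCCCO[Si](C)(C)C(C)(C)C
A2 | alternative 2 | tert-butyl({7-[(3S)-5-methoxy-3,5-dimethyl-1,2-dioxolan-3-yl]heptyl}oxy)dimethylsilane | CC(C)(C)[Si](C)(C)OCCCCCCC[C@@]1(C)CC(C)(OC)OO1
A3 | alternative 2 | 2,2'-methylenebis[(2R)-2-methyloxetane] | C[C@@]1(CCO1)C[C@@]2(C)CCO2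
A4 | alternative 3 | methyl 3-methoxy-3-[(triethylsilyl)peroxy]butanoate | COC(=O)CC(C)(OC)OO[Si](CC)(CC)CC
A5 | alternative 3 | tert-butyldimethyl[(8-methylnon-8-en-1-yl)oxy]silane | C=C(C)CCCCCCCO[Si](C)(C)C(C)(C)C
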